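(Readings and results were computed for an exercise, noise included.)

- The easy step is the charge: if the first and second nucleophile took the intermediate equally well, the share of target in target plus other capture product would equal the charged share of first nucleophile, 74.1% in the flask.

all flasks: starting material 0.12 M
- cedar: first nucleophile 1.3 equiv; second nucleophile 0.70 equiv; run made earlier
- ash: first nucleophile 3 equiv; second nucleophile 0.70 equiv; run made earlier
- larch: first nucleophile 2 equiv; second nucleophile 1 equiv; run made earlier
- flask: first nucleophile 2.00 equiv; second nucleophile 0.700 equiv; time 8.0 h

| run | time / h | target / % | other capture product / % |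
|---|---|---|---|
| cedar | 0.833 | 21.2 | 9.5 |
| cedar | 1.33 | 27.7 | 9.8 |
| cedar | 2.00 | 31.8 | 12.4 |
| cedar | 2.50 | 33.9 | 10.6 |
| cedar | 4.00 | 38.7 | 11.5 |
| cedar | 6.00 | 40.3 | 12.4 |
| cedar | 10.0 | 41.9 | 12.9 |
| ash | 0.500 | 16.7 | 2.2 |
| ash | 1.33 | 32.5 | 4.6 |
| ash | 2.50 | 39.5 | 6.5 |
| ash | 4.00 | 42.8 | 4.8 |
| ash | 6.00 | 44.1 | 6.9 |
| ash | 8.00 | 46.7 | 6.4 |
| ash | 10.0 | 48.1 | 5.1 |
| larch | 2.00 | 33.1 | 9.5 |
| larch | 4.00 | 41.5 | 10.2 |
| larch | 6.00 | 41.4 | 10.2 |
| larch | 8.00 | 43.7 | 10.5 |
| larch | 10.0 | 44.9 | 10.8 |

(standard deviation of a reading: 1 percentage point)

- what was read earlier has a scatter of 1 percentage point, one standard deviation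
- steps under discussion: starting material -> intermediate; first nucleophile + intermediate -> target; second nucleophile + intermediate -> other capture product; starting material <-> dormant form; target -> over-reaction product; 2 second nucleophile -> homo dimer

* share of target in target plus other capture product at 6.0 min
* share of target in target plus other capture product at 8.0 h
* which of target and other capture product there is more of at 8.0 h

- The first cedar reading has a target to other capture product ratio of 2.23, which gives 1.20 for the selectivity factor S: that ratio divided by charged [first nucleophile] over charged [second nucleophile], so the symmetric case is S = 1.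
- I take this as my upper bound, since that reading comes later than 6.0 min and the cedar ratio climbs to 3.25; in the flask it gives a share of 77.4%.
- A straight line through the first two cedar ratios, run back to time zero, gives S = 0.665, so my lower bound for the flask is 65.5%; both ends are readings and carry the scatter of 1 percentage point.
- The symmetric share lies inside this bracket, so the bracket leaves open which nucleophile takes the intermediate faster.
- The forecast gives 79.5% at 6.0 min, 83.5% at 8.0 h and target in the lead, saying “At 6 min, target/other is about 4”; its early share stands above my bracket.
- The flask gives 68.7% at 6.0 min, inside the bracket, which is S = 0.770; at 8.0 h it gives 83.7%, with target leading at 44.2% against 8.63%.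

    starting material → intermediate (k = 0.540 /h)
    first nucleophile + intermediate → target (k = 330 /M/h)
    second nucleophile + intermediate → other capture product (k = 490 /M/h)
    starting material ⇌ dormant form (K = 21.0, k = 0.550 /h)
    target → over-reaction product (k = 0.00180 /h)
    2 second nucleophile → homo dimer (k = 16.0 /M/h)

- The neighbour flask, charged with 1.80 equiv of second nucleophile and otherwise the same, gets the same two values of S, which bracket its share at 6.0 min between 42.5% and 57.2%; it gives 50.2%, and at 8.0 h its share is 78.1%, with second nucleophile at 1.7% of its own charge.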